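## Structural features

The target is a flavanone in which a hexasubstituted benzene ring A (C5 OH, C6 CH3, C7 OCH3, C8 CH3) is fused along its C4a–C8a edge to the dihydropyranone ring C (O1, C2, C3, C4=O), and C2 carries ring B, a 1,4-benzoquinone bound through C1' with carbonyls at C2' and C5' and a methoxy group at C4'. C2 is the only stereocenter (S) and has no stereogenic neighbour, so its configuration must come from a catalyst or reagent. The fragile parts are the quinone, which is reducible and adds nucleophiles, and the C2–H bond, which is α to O1, allylic to the quinone and β to the C4 carbonyl: base opens ring C by retro-oxa-Michael reaction or tautomerises the alkylquinone to a quinone methide, and either event erases C2. The C5 hydroxyl is hydrogen-bonded to the C4 carbonyl, which makes an acetal on this oxygen unusually easy to remove at the end. The real difficulty is to create C2 enantioselectively beside a ring that cannot travel as a quinone through bond-forming chemistry, on a ring A that has no free position and whose three oxygens must end as OH, OCH3 and ring ether in a fixed order. Ring B is therefore carried as a 2-hydroxy-4-methoxyphenyl group, whose free position para to the hydroxyl (C5') is oxidised late. The key step uses the fact that ring C has O1–C2 and C3–C4 on the two sides of the C8a–C4a edge of ring A: O1–C8a–C4a–C4 is the oxa-diene of an ortho-quinone methide and C2–C3 is the double bond of a styrene. The C2' hydroxyl of ring B serves first as the hydrogen-bond handle for the chiral acid and later becomes the C2' carbonyl oxygen.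

## Logic of the disconnections

13 ⇒ 12. The O–CH2 bond of an acetal on the C5 oxygen is cut. A free C5 hydroxyl would expose the electron-rich ring A to the two oxidations that precede, so it stays masked until the end. The gain is selectivity in those oxidations. The demand is a cleavage that is acidic and free of base and nucleophiles, because of the quinone and of C2.

12 ⇒ 10 (through 11). The C4=O bond is removed, leaving a C4 methylene. C4 is benzylic to ring A and activated by three oxygen donors, so it can be oxidised after ring C exists. The gain is that ring C becomes a plain chromane, open to a cycloaddition. The demand is that hydride abstraction chooses C4 and not C2, which is why ring B must already be the electron-poor quinone at this stage.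

10 ⇒ 9. The C5'=O bond is cut and ring B is returned to the phenol oxidation level. A quinone would not survive the ring-forming step, and the phenol is needed there as a binding site. The gain is a stable, electron-rich aryl group. The demand is a para-selective phenol oxidation that leaves ring A alone; this is secured because ring A then has neither a free hydroxyl nor a free position.

9 ⇒ 5 + 7 (through 8). O1–C2 and C3–C4 are cut together, the retron of an oxa-[4+2] cycloaddition. This divides the molecule into two aromatic halves of similar size and removes the only stereocenter. The demand is that a chiral Brønsted acid generates 8 from a primary benzylic alcohol, holds both partners, and controls the face of the styrene.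

5 ⇒ 4. A C4–H bond is cut (alcohol to aldehyde). The hydroxymethyl phenol is the labile precursor of 8 and should be made last, by a mild hydride reduction. The demand is to stop at the alcohol and to use it without storage.

4 ⇒ 3. The O–CH2OCH3 bond is cut, which gives a diol with two equivalent hydroxyls. The forward monoprotection is selective because, after the first alkylation, the remaining hydroxyl is tied up in a hydrogen bond to the formyl oxygen. A diol without that carbonyl group would be protected statistically.

3 ⇒ 2. The O–CH3 bond at the future C7 oxygen is cut. The demand is that one methyl electrophile selects the hydroxyl para to the formyl group, which is the most acidic one.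

2 ⇒ 1. The two ring C–CH3 bonds (future C6 and C8) are cut. Because the one-carbon unit that becomes C4 is already on the ring, it blocks the position between the two ortho oxygens and only the two wanted carbons can be methylated. A sequence that methylates an arene lacking this carbon, and adds the one-carbon unit afterwards, was rejected: three ring positions would compete for the methyl groups, and the later hydroxymethylation tends to run on to diarylmethanes. The demand is control of the degree of C-alkylation.

7 ⇒ 6. The vinyl C=C bond is cut (olefination retron). The demand is only that the free phenol be tolerated, which an excess of ylide allows.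

## Other disconnections considered

Alternative 1: The cut runs through ring A itself, at C4a–C8a. The benzene ring is unfolded to the open-chain, doubly C-methylated 3,5,7-triketo ester A2, whose far end already holds the silyl-protected carbinol carbon that becomes C2.
- Forward key step: Mg(OCH3)2 would chelate the polyketone, the C4a methylene would attack the ester carbonyl (Claisen condensation), and enolisation would give the acylphloroglucinol A1. Desilylation, closure of O1–C2 with inversion (Mitsunobu reaction, so that 3R maps onto 2S), methylation of the C7 oxygen and oxidative demethylation of the trimethoxyphenyl ring with (NH4)2Ce(NO3)6 would follow.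
- In its favour: the substitution pattern of ring A is fixed by the chain, so no aromatic substitution has to be steered. The C4 carbonyl is present from the outset, so no late benzylic oxidation is needed; on this point the alternative is the better one. The stereocenter rests on an acyclic carbinol accessible by standard asymmetric aldol or ketone-reduction chemistry, at least the equal of the chosen plan in precedent.
- Against it here: the silyloxy group is β to a ketone flanked by acidic methylenes, and in the basic, chelating medium an E1cB elimination would destroy the stereocenter. The later ring closure must invert a carbinol attached to a very electron-rich aryl group, where ionisation competes with clean displacement. A1 has three free phenols of which one must be methylated. A2 has to be built by several consecutive enolate acylations.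
- Comparison: on structure, each plan makes one ring in its key event, but the chosen plan makes ring C and C2 together, whereas this key step creates no stereocenter. On mechanism, the Claisen folding is well understood and not less reliable than the cycloaddition. On step economy, the linear polyketone assembly plus about four steps after the key step should be clearly longer than nine steps.

Alternative 2: Ring A is removed entirely and ring C is kept. The cuts are C5–C6, C7–C8, C8–C8a and C4a–C5, leading back to the enantiopure dihydropyranone diazoketone A4 and 1-methoxypropyne A5.
- Forward key step: irradiation of A4 would trigger a Wolff rearrangement in which the pyranone carbon migrates (C8–C8a) to the ketene stage. [2+2] addition of A5 would form C5–C6 and C7–C8, and four-electron ring opening followed by six-electron closure through C4a–C5 would lead to the phenol A3.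
- In its favour: the hexasubstituted ring is built regiospecifically, the polarity of the ynol ether deciding where CH3 and OCH3 go. A3 already has the free C5 hydroxyl, the C7 methyl ether and the C4 carbonyl, so a single oxidation of ring B would reach the target. After the key step this is shorter than the chosen plan and needs no protecting group on ring A; both points are better.
- Against it here: A4 is a demanding substrate. A diazo group must be placed on an ethyl ketone in the presence of the more acidic C3 methylene. The cross-conjugated pyranone is itself a chromophore with its own photochemistry. The 2-aryl stereocenter, set earlier by an asymmetric hetero-Diels–Alder reaction, must survive light and the heating that the electrocyclic steps usually need, although an electron-rich 2-aryl-dihydropyranone can open reversibly at O1–C2. A5 is volatile and must be prepared. The final (NH4)2Ce(NO3)6 oxidation would meet a free, electron-rich ring A phenol.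
- Comparison: on structure, the alternative maps most directly onto the oxidation pattern of the target (better). On mechanism, it relies on four consecutive pericyclic events on an untested substrate, against one catalysed cycloaddition. On step economy, the short endgame is offset by the long way to A4, so the total should be similar or higher.

Alternative 3: The cuts are C4a–C4, C4–C3 and O1–C2. Ring C is assembled from the iodophenol A7, carbon monoxide A9 and the arylacetylene A8.
- Forward key step: PdCl2(PPh3)2 would join the three components in a carbonylative Sonogashira coupling (C4a–C4 and C4–C3), and the phenol oxygen would then close 6-endo-dig onto the alkyne to give the flavone A6. Enantioselective hydrogenation or conjugate reduction of C2=C3, hydrogenolysis of the two benzyl ethers and oxidation of the resulting 3-hydroxy-4-methoxyphenyl ring with (KSO3)2NO would complete the route; that oxidation attacks the position para to the hydroxyl and gives the same quinone.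
- In its favour: three components are joined in one flask. A6 is a flat, achiral, robust intermediate. The C4 carbonyl is in place, so no benzylic oxidation is needed (better than the chosen plan). The stereocenter is introduced late and has few steps in which to erode (equal or better). The quinone-forming step is of the same type as in the chosen plan (equal).
- Against it here: A7 is a hexasubstituted, electron-rich aryl iodide flanked by two ortho substituents, so oxidative addition and CO insertion are slow; direct coupling without CO, or 5-exo closure, can compete. The enantioselective reduction of a flavone double bond (a trisubstituted vinylogous ester next to a peri benzyloxy group) has few precedents and tends to run on to the C4 alcohol, which would require re-oxidation. The benzyl ethers must be hydrogenolysed without reducing the ketone. A7 needs the same ring A chemistry as the chosen plan plus benzylation and iodination.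
- Comparison: on structure, both plans are convergent couplings of a ring A phenol with a ring B styrene or alkyne. On mechanism, the chosen plan forms ring C and C2 in one event; here ring formation and stereocontrol are separate, and the second is the less certain. On step economy, the two plans are about equal.

Key step: step 6

Assumption: the sense of induction of the chiral acid cannot be predicted with certainty for a methide carbon without substituent; the (R)-acid is written, and its mirror image is to be used if a test run shows the 2R product.

Check of structures: with O1 > C1' > C3 > H the descriptor at C2 is S in 9 and stays S through 13, and para-oxidation of the C2' phenol puts the carbonyls at C2' and C5' with OCH3 at C4'; nothing had to be corrected.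

Commercial starting materials: 1 and 6.

Step 1
Reactants: 1 2,4,6-trihydroxybenzaldehyde
Product: 2 2,4,6-trihydroxy-3,5-dimethylbenzaldehyde
Conditions: NaOCH3 (3.2 equiv), CH3I (2.2 equiv), CH3OH, 0 °C → rt
Reagents that add atoms: iodomethane, CI
Why: C-alkylation of a phloroglucinol polyanion, the known C-methylation of acylphloroglucinols; the formyl carbon (the future C4) already occupies the position between the two ortho oxygens, so the only nucleophilic ring carbons left are the future C6 and C8. CH3I is limited to 2.2 equiv and the temperature kept low to hold back O-methylation and a third, dearomatising C-methylation.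

Step 2
Reactants: 2 2,4,6-trihydroxy-3,5-dimethylbenzaldehyde
Product: 3 2,6-dihydroxy-4-methoxy-3,5-dimethylbenzaldehyde
Conditions: CH3I (1.05 equiv), K2CO3 (1.0 equiv), acetone, rt
Reagents that add atoms: iodomethane, CI
Why: Williamson ether synthesis under weak base; the hydroxyl para to the formyl group is the most acidic and is never engaged in the hydrogen bond to the carbonyl oxygen (the established order of reactivity of 2,4,6-trihydroxyaryl carbonyl compounds), so one equivalent of CH3I should methylate the future C7 oxygen.

Step 3
Reactants: 3 2,6-dihydroxy-4-methoxy-3,5-dimethylbenzaldehyde
Product: 4 2-hydroxy-4-methoxy-6-(methoxymethoxy)-3,5-dimethylbenzaldehyde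
Conditions: CH3OCH2Cl (1.1 equiv), K2CO3 (1.2 equiv), acetone, 0 °C → rt
Reagents that add atoms: chloromethyl methyl ether, COCCl
Why: O-alkylation of a phenoxide to the methoxymethyl acetal; the two hydroxyls of 3 are equivalent, and once one is protected the other is held in the hydrogen bond to the formyl oxygen and is alkylated much more slowly, so one equivalent should give the monoacetal. This internal differentiation is the reason for carrying the one-carbon unit as an aldehyde.

Step 4
Reactants: 4 2-hydroxy-4-methoxy-6-(methoxymethoxy)-3,5-dimethylbenzaldehyde
Product: 5 2-(hydroxymethyl)-5-methoxy-3-(methoxymethoxy)-4,6-dimethylphenol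
Conditions: NaBH4 (1 equiv), THF/CH3OH, 0 °C, short contact; aq. NH4Cl; used at once
Reagents that add atoms: none
Why: Borohydride reduction of a salicylaldehyde to the ortho-hydroxybenzyl alcohol; low temperature, short contact and a mildly acidic quench guard against over-reduction through phenoxide-assisted loss of hydroxide. Because every ring position of 5 is substituted, the usual self-alkylation of electron-rich hydroxybenzyl alcohols to diarylmethanes is shut off, but 5 is still used without storage.

Step 5
Reactants: 6 2-hydroxy-4-methoxybenzaldehyde
Product: 7 5-methoxy-2-vinylphenol
Conditions: CH3PPh3Br (2.3 equiv), KOC(CH3)3 (2.4 equiv), THF, 0 °C → rt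
Reagents that add atoms: methyltriphenylphosphonium bromide, C[P+](c1ccccc1)(c1ccccc1)c1ccccc1.[Br-]
Why: Wittig methylenation of an unprotected salicylaldehyde; the first equivalent of base forms the phenoxide and the ylide then converts CHO into CH=CH2. 7 polymerises easily and is kept cold with a trace of BHT and used soon.

Step 6
Reactants: 5 2-(hydroxymethyl)-5-methoxy-3-(methoxymethoxy)-4,6-dimethylphenol; 7 5-methoxy-2-vinylphenol
Product: 9 (2S)-2-(2-hydroxy-4-methoxyphenyl)-7-methoxy-5-(methoxymethoxy)-6,8-dimethylchromane, via ortho-quinone methide 8 (not isolated)
Conditions: (R)-3,3'-bis(2,4,6-triisopropylphenyl)-1,1'-binaphthyl-2,2'-diyl hydrogen phosphate (10 mol %), 7 (2 equiv), slow addition of 5, 3 Å MS, toluene, 0 °C → rt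
Reagents that add atoms: none
Why: The phosphoric acid protonates the benzylic hydroxyl of 5 and, helped by the oxygen donors at C5, C7 and C8a, expels water to give ortho-quinone methide 8 as a hydrogen-bonded ion pair, while its phosphoryl oxygen binds the phenol OH of 7. The closest known reaction type is the chiral phosphoric acid-catalysed oxa-[4+2] cycloaddition of ortho-quinone methides, formed in the flask from ortho-hydroxybenzyl alcohols, with 2-vinylphenols; 8 differs only in having no substituent on the methide carbon. Ring C closes in an inverse-demand hetero-Diels–Alder mode, four atoms (O1, C8a, C4a, C4) from 8 and two (C3, C2) from 7; the addition is concerted but asynchronous with C3–C4 leading, and in the stepwise limit O1–C2 would close 6-exo-trig onto the benzylic cation stabilised by the para methoxy group. C2 is the only new stereocenter and is under catalyst control: two-point binding of methide and phenol places one face of the styrene against 8 inside the pocket of the 3,3'-aryl groups. Regiochemistry follows from polarity, the electrophilic methide carbon meeting the styrene terminus made nucleophilic by the para methoxy and ortho hydroxyl groups. The step also needs cross-addition to win over self-condensation of 8, over O-alkylation of the phenol of 7 and over acid-induced dimerisation of 7; the fully substituted ring A (no position for Friedel–Crafts attack), the slow addition of 5, the excess of 7 and the weak acid secure this. The aryl methoxymethyl acetal should be inert to this acid at or below room temperature.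

Step 7
Reactants: 9 (2S)-2-(2-hydroxy-4-methoxyphenyl)-7-methoxy-5-(methoxymethoxy)-6,8-dimethylchromane
Product: 10 2-methoxy-5-[(2S)-7-methoxy-5-(methoxymethoxy)-6,8-dimethyl-3,4-dihydro-2H-chromen-2-yl]cyclohexa-2,5-diene-1,4-dione
Conditions: (KSO3)2NO (2.5 equiv), aq. KH2PO4, acetone, 0 °C → rt
Reagents that add atoms: potassium nitrosodisulfonate, [K+].[K+].[O-]S(=O)(=O)N([O])S(=O)(=O)[O-]
Why: Teuber oxidation: one equivalent of the nitroxyl radical removes the phenolic hydrogen, a second bonds through oxygen to the free para carbon C5', and loss of imidodisulfonate gives the para-quinone with carbonyls at C2' and C5' and OCH3 at C4'. Ring A has no free hydroxyl and no free position, the buffered medium is near neutral, and C2 is not involved.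

Step 8
Reactants: 10 2-methoxy-5-[(2S)-7-methoxy-5-(methoxymethoxy)-6,8-dimethyl-3,4-dihydro-2H-chromen-2-yl]cyclohexa-2,5-diene-1,4-dione
Product: 12 2-methoxy-5-[(2S)-7-methoxy-5-(methoxymethoxy)-6,8-dimethyl-4-oxo-3,4-dihydro-2H-chromen-2-yl]cyclohexa-2,5-diene-1,4-dione, via C4 alcohol 11 (not isolated)
Conditions: DDQ (2.5 equiv), CH2Cl2/H2O (10:1), 0 °C → rt
Reagents that add atoms: water, O
Why: DDQ abstracts hydride from C4, which is benzylic to ring A and stabilised by the oxygens at C5, C7 and C8a; water traps the cation as alcohol 11, and a second hydride abstraction from its carbinol carbon gives the ketone, after which the acylated ring A is inert (the known DDQ oxidation of electron-rich arylalkanes to aryl ketones in wet solvent). C2–H is spared because ring B is already an electron-poor quinone, which is why step 7 comes first; the C4 center of 11 (both epimers) is destroyed again and C2 is untouched.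

Step 9
Reactants: 12 2-methoxy-5-[(2S)-7-methoxy-5-(methoxymethoxy)-6,8-dimethyl-4-oxo-3,4-dihydro-2H-chromen-2-yl]cyclohexa-2,5-diene-1,4-dione
Product: 13 2-[(2S)-5-hydroxy-7-methoxy-6,8-dimethyl-4-oxo-3,4-dihydro-2H-chromen-2-yl]-5-methoxycyclohexa-2,5-diene-1,4-dione
Conditions: CF3CO2H/CH2Cl2 (1:9), 0 °C → rt; aq. work-up
Reagents that add atoms: none
Why: Acid-catalysed cleavage of the aryl methoxymethyl acetal, especially easy here because the released C5 hydroxyl forms the hydrogen bond to C4=O. The acid is non-nucleophilic (chloride could add to the quinone) and no base is present, so the quinone should survive and ring C should not open by retro-oxa-Michael reaction, leaving C2 intact.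

Compound list

1 | 2,4,6-trihydroxybenzaldehyde | O=Cc1c(O)cc(O)cc1O | starting material
2 | 2,4,6-trihydroxy-3,5-dimethylbenzaldehyde | O=Cc1c(O)c(C)c(O)c(C)c1O | intermediate
3 | 2,6-dihydroxy-4-methoxy-3,5-dimethylbenzaldehyde | O=Cc1c(O)c(C)c(OC)c(C)c1O | intermediate
4 | 2-hydroxy-4-methoxy-6-(methoxymethoxy)-3,5-dimethylbenzaldehyde | O=Cc1c(O)c(C)c(OC)c(C)c1OCOC | intermediate
5 | 2-(hydroxymethyl)-5-methoxy-3-(methoxymethoxy)-4,6-dimethylphenol | OCc1c(O)c(C)c(OC)c(C)c1OCOC | intermediate
6 | 2-hydroxy-4-methoxybenzaldehyde | COc1ccc(C=O)c(O)c1 | starting material
7 | 5-methoxy-2-vinylphenol | C=Cc1ccc(OC)cc1O | intermediate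
8 | 3-methoxy-5-(methoxymethoxy)-2,4-dimethyl-6-methylidenecyclohexa-2,4-dien-1-one (ortho-quinone methide, not isolated) | C=C1C(=O)C(C)=C(OC)C(C)=C1OCOC | intermediate
9 | (2S)-2-(2-hydroxy-4-methoxyphenyl)-7-methoxy-5-(methoxymethoxy)-6,8-dimethylchromane | COc1ccc(c(O)c1)[C@@H]1CCc2c(OCOC)c(C)c(OC)c(C)c2O1 | intermediate
10 | 2-methoxy-5-[(2S)-7-methoxy-5-(methoxymethoxy)-6,8-dimethyl-3,4-dihydro-2H-chromen-2-yl]cyclohexa-2,5-diene-1,4-dione | COC1=CC(=O)C([C@@H]2CCc3c(OCOC)c(C)c(OC)c(C)c3O2)=CC1=O | intermediate
11 | 2-[(2S)-4-hydroxy-7-methoxy-5-(methoxymethoxy)-6,8-dimethyl-3,4-dihydro-2H-chromen-2-yl]-5-methoxycyclohexa-2,5-diene-1,4-dione (both C4 epimers, not isolated) | COC1=CC(=O)C([C@@H]2CC(O)c3c(OCOC)c(C)c(OC)c(C)c3O2)=CC1=O | intermediate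
12 | 2-methoxy-5-[(2S)-7-methoxy-5-(methoxymethoxy)-6,8-dimethyl-4-oxo-3,4-dihydro-2H-chromen-2-yl]cyclohexa-2,5-diene-1,4-dione | COC1=CC(=O)C([C@@H]2CC(=O)c3c(OCOC)c(C)c(OC)c(C)c3O2)=CC1=O | intermediate
13 | 2-[(2S)-5-hydroxy-7-methoxy-6,8-dimethyl-4-oxo-3,4-dihydro-2H-chromen-2-yl]-5-methoxycyclohexa-2,5-diene-1,4-dione | COC1=CC(=O)C([C@@H]2CC(=O)c3c(O)c(C)c(OC)c(C)c3O2)=CC1=O | target

Total step count: 9. Longest linear sequence: 8 steps (steps 1–4 and 6–9, from 1 to 13); step 5 is the one-step side branch.

Least certain steps

Step 6 (key step). Several processes may go wrong. Ionisation of a primary benzylic alcohol by a weak acid may be slow. The unhindered methide, once formed, may add through a loosely bound or uncatalysed pathway, giving poor facial selectivity. Self-condensation of the methide and acid-induced dimerisation of the styrene compete. Reversible ionisation of the O1–C2 bond of the product, next to an electron-rich aryl group, could erode the configuration. Fallback, setting out from 5 and 7 and returning at 9: the cycloaddition is run without chiral control, with diphenyl phosphate (10–20 mol %) in toluene at 40–60 °C and an excess of 7, which should give racemic 2-(2-hydroxy-4-methoxyphenyl)-7-methoxy-5-(methoxymethoxy)-6,8-dimethylchromane F1. Preparative chromatography on a chiral stationary phase then separates 9 from its (2R)-enantiomer F2, which is set aside.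

Step 1. What may go wrong is loss of control over the degree and site of alkylation: a third C-methylation that dearomatises the ring, and O-methylation in place of C-methylation. Fallback, setting out from 1 and returning at 2, by halogenation and cross-coupling: 1 is fully protected (NaH, CH3OCH2Cl, DMF) to 2,4,6-tris(methoxymethoxy)benzaldehyde F3. N-Bromosuccinimide in CH3CN brominates the only two free positions to give 3,5-dibromo-2,4,6-tris(methoxymethoxy)benzaldehyde F4. A twofold Suzuki–Miyaura methylation (trimethylboroxine, Pd(OAc)2/SPhos, K3PO4, toluene/H2O, 100 °C) gives 2,4,6-tris(methoxymethoxy)-3,5-dimethylbenzaldehyde F5. HCl in CH3OH removes the three acetals to return 2.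

Step 8. What may go wrong: the oxidation may stall at the alcohol stage. The alcohol may ionise and lose H3, and the resulting alkene may be aromatised by DDQ to a benzopyrylium ion with loss of C2. The acidic hydroquinone may cause premature loss of the acetal, which is harmless. Fallback, setting out from 10 and returning at 12, with no new compound (F0): the two oxidation events are separated. DDQ (1.1 equiv) at 0 °C is used only for the hydride abstraction, 11 is isolated by rapid filtration, and it is then oxidised with Dess–Martin periodinane buffered with NaHCO3 in CH2Cl2. This oxidant cannot abstract hydride from C2 or dehydrogenate ring C.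

Step 7. What may go wrong: the phenoxyl radical may couple at an ortho carbon instead of the para carbon. Oxidation may continue at the benzylic C2–H through a quinone-methide tautomer. Conversion may be incomplete because the lipophilic substrate mixes poorly with the aqueous oxidant. Fallback, setting out from 9 and returning at 10, by two-electron oxidation: PhI(OAc)2 (2.2 equiv) in CH3OH at 0 °C should convert the phenol into the para-quinone monoketal 2-[(2S)-7-methoxy-5-(methoxymethoxy)-6,8-dimethyl-3,4-dihydro-2H-chromen-2-yl]-4,4,5-trimethoxycyclohexa-2,5-dien-1-one F6. Mild hydrolysis of the ketal (pyridinium p-toluenesulfonate, acetone/H2O, rt) then gives 10 without touching the aryl acetal.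

## Further compounds

F1 | step 6 | racemic 2-(2-hydroxy-4-methoxyphenyl)-7-methoxy-5-(methoxymethoxy)-6,8-dimethylchromane | COc1ccc(C2CCc3c(OCOC)c(C)c(OC)c(C)c3O2)c(O)c1
F2 | step 6 | (2R)-2-(2-hydroxy-4-methoxyphenyl)-7-methoxy-5-(methoxymethoxy)-6,8-dimethylchromane | COc1ccc(c(O)c1)[C@H]1CCc2c(OCOC)c(C)c(OC)c(C)c2O1
F3 | step 1 | 2,4,6-tris(methoxymethoxy)benzaldehyde | O=Cc1c(OCOC)cc(OCOC)cc1OCOC
F4 | step 1 | 3,5-dibromo-2,4,6-tris(methoxymethoxy)benzaldehyde | O=Cc1c(OCOC)c(Br)c(OCOC)c(Br)c1OCOC
F5 | step 1 | 2,4,6-tris(methoxymethoxy)-3,5-dimethylbenzaldehyde | O=Cc1c(OCOC)c(C)c(OCOC)c(C)c1OCOC
F0 | step 8 | none | none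
F6 | step 7 | 2-[(2S)-7-methoxy-5-(methoxymethoxy)-6,8-dimethyl-3,4-dihydro-2H-chromen-2-yl]-4,4,5-trimethoxycyclohexa-2,5-dien-1-one | COC1=CC(=O)C([C@@H]2CCc3c(OCOC)c(C)c(OC)c(C)c3O2)=CC1(OC)OC
A1 | alternative 1 | (3R)-3-[(tert-butyldimethylsilyl)oxy]-1-(2,4,6-trihydroxy-3,5-dimethylphenyl)-3-(2,4,5-trimethoxyphenyl)propan-1-one | COc1cc(OC)c(OC)cc1[C@H](O[Si](C)(C)C(C)(C)C)CC(=O)c1c(O)c(C)c(O)c(C)c1O
A2 | alternative 1 | methyl (9R)-9-[(tert-butyldimethylsilyl)oxy]-2,4-dimethyl-3,5,7-trioxo-9-(2,4,5-trimethoxyphenyl)nonanoate | COC(=O)C(C)C(=O)C(C)C(=O)CC(=O)C[C@@H](O[Si](C)(C)C(C)(C)C)c1cc(OC)c(OC)cc1OC
A3 | alternative 2 | (2S)-5-hydroxy-7-methoxy-6,8-dimethyl-2-(2,4,5-trimethoxyphenyl)chroman-4-one | COc1cc(OC)c(OC)cc1[C@@H]1CC(=O)c2c(O)c(C)c(OC)c(C)c2O1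
A4 | alternative 2 | (2S)-6-(2-diazopropanoyl)-2-(2,4,5-trimethoxyphenyl)-2,3-dihydro-4H-pyran-4-one | CC(=[N+]=[N-])C(=O)C1=CC(=O)C[C@H](O1)c1cc(OC)c(OC)cc1OC
A5 | alternative 2 | 1-methoxyprop-1-yne | CC#COC
A6 | alternative 3 | 5-(benzyloxy)-2-[3-(benzyloxy)-4-methoxyphenyl]-7-methoxy-6,8-dimethyl-4H-chromen-4-one | COc1ccc(cc1OCc1ccccc1)-c1cc(=O)c2c(OCc3ccccc3)c(C)c(OC)c(C)c2o1
A7 | alternative 3 | 3-(benzyloxy)-2-iodo-5-methoxy-4,6-dimethylphenol | Oc1c(I)c(OCc2ccccc2)c(C)c(OC)c1C
A8 | alternative 3 | 2-(benzyloxy)-4-ethynyl-1-methoxybenzene | C#Cc1ccc(OC)c(OCc2ccccc2)c1
A9 | alternative 3 | carbon monoxide | [C-]#[O+]
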